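**Plan**

- Retrosynthetic cuts: O–C11 aryl ether (Mitsunobu), the C6 carbonyl (allylic C–H oxidation), C9–C11 (methylenation and hydroboration of a C9 ketone), C3–C4 (radical closure of ring A), then C1–C10 and C10–CH3 (two enolate alkylations).
- Enabling feature: ring B with its C8 methyl, the C7=C8 double bond and the C5 stereocentre is (S)-carvone. The isopropenyl group is C4 plus one of its methyls and the carvone carbonyl is C9, so a tertiary C4 radical sits six atoms from a nitrile carbon C3 hung on C10.
- Forward order: ring B is bought, C10 is made quaternary, ring A closes through C3–C4, C11 is added at C9, C3 is reduced, the coumarin is joined at C11 and C6 is oxidised last.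
- Stereochemistry: C5 comes from carvone; C10 from alkylation anti to the isopropenyl group; C9 from hydroboration anti to the C10 methyl; C3 from equatorial hydride delivery (axial OH).

Key step: step 3

Remark: drimane numbering is used throughout (ring A = C1–C5, C10; ring B = C5–C10; C11 on C9, C12 on C8, C13 and C14 on C4, C15 on C10). The target is (3S,5S,9R,10S) in this numbering. Faces are described relative to the C10 methyl (C15).

Assumption: the C6 epimer ratio of compound 2 does not matter, because that carbon becomes a planar enolate again in step 2.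

**Step 1**
Reactants: 1 (S)-(+)-carvone
Product: 2 trans-6-methylcarvone
Conditions: LiN(i-Pr)2, THF, −78 °C; MeI, −78 → 0 °C
Reagents that add atoms: methyl iodide, CI
Why: Kinetic deprotonation at the alpha-prime carbon of the enone (future C10) followed by SN2 enolate alkylation is the standard way to methylate carvone; the new centre is erased again in step 2.

**Step 2**
Reactants: 2 trans-6-methylcarvone; 3 acrylonitrile
Product: 4 6-(2-cyanoethyl)-6-methylcarvone (cyanoethyl trans to the isopropenyl group)
Conditions: LiN(i-Pr)2, THF, −78 °C; acrylonitrile added slowly, −78 °C; AcOH quench at −78 °C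
Reagents that add atoms: none
Why: Michael addition of the tetrasubstituted lithium enolate to acrylonitrile should occur on the face anti to the pseudoaxial isopropenyl group, which fixes quaternary C10 with the C1 chain trans to the C4 arm; the cold acid quench is meant to stop a second, intramolecular Michael addition.

**Step 3**
Reactants: 4 6-(2-cyanoethyl)-6-methylcarvone
Product: 6 trans-fused 11-nordrim-7-ene-3,9-dione, via C3 ketimine 5 (not isolated)
Conditions: Fe(acac)3 (30 mol %), PhSiH3, EtOH, 0.01 M, degassed, 60 °C; then 1 M HCl, THF, rt
Reagents that add atoms: water, O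
Why: An iron hydride formed from Fe(acac)3, PhSiH3 and EtOH transfers a hydrogen atom to the terminal CH2 of the isopropenyl group, the tertiary C4 radical adds to the nitrile carbon C3, the iminyl radical is reduced by divalent iron and protonated to ketimine 5, and aqueous acid hydrolyses 5 to the C3 ketone. The closest known reaction type is the iron-hydride hydrogen-atom-transfer reductive cyclisation of alkenyl nitriles to cyclic ketones. Ring A closes in the 6-exo-dig mode through the C3–C4 bond. No stereocentre is created (C4 carries two methyls, C3 is trigonal), and the trans ring fusion follows from the trans arrangement of the two arms set in step 2, which can only be bridged diequatorially. The step needs hydrogen-atom transfer to the electron-rich 1,1-disubstituted alkene and not to the conjugated trisubstituted enone alkene, and ring closure faster than reduction of the radical. This should be secured by the known preference of metal hydrides for electron-rich alkenes, by the enone being out of reach of C4 (only a four-membered ring could form), by the quaternary C10 holding the nitrile near C4 (Thorpe–Ingold effect) and by high dilution against intermolecular Giese addition.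

**Step 4**
Reactants: 6 trans-fused 11-nordrim-7-ene-3,9-dione
Product: 7 3,3-(ethylenedioxy)-11-nordrim-7-en-9-one
Conditions: ethylene glycol, p-TsOH (cat.), benzene, reflux, Dean–Stark
Reagents that add atoms: ethylene glycol, OCCO
Why: Acid-catalysed ketalisation should select the saturated C3 ketone, because the C9 carbonyl is conjugated and flanked by the quaternary C10 and the C8 methyl and ketalises far more slowly.

**Step 5**
Reactants: 7 3,3-(ethylenedioxy)-11-nordrim-7-en-9-one
Product: 8 3,3-(ethylenedioxy)drima-7,9(11)-diene
Conditions: Ph3PCH3Br, KOt-Bu, toluene, 100 °C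
Reagents that add atoms: methyltriphenylphosphonium bromide, C[P+](c1ccccc1)(c1ccccc1)c1ccccc1.[Br-]
Why: Wittig methylenation with the ylide generated by potassium tert-butoxide at elevated temperature is an established answer to hindered ketones and should turn the C9 carbonyl into the exocyclic C9=C11 alkene, the ketal being inert to base.

**Step 6**
Reactants: 8 3,3-(ethylenedioxy)drima-7,9(11)-diene
Product: 10 3,3-(ethylenedioxy)drim-7-en-11-ol, via alkylborane 9 (not isolated)
Conditions: 9-BBN, THF, 0 → 50 °C; then NaOH, H2O2, H2O, 0 °C → rt
Reagents that add atoms: hydrogen peroxide, OO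
Why: Hydroboration–oxidation with the bulky 9-BBN should place boron on the terminal C11 of the 1,1-disubstituted alkene and deliver hydrogen to C9 syn from the face opposite the axial C10 methyl, which sets C9 (H9 cis to H5, C11 equatorial); the trisubstituted C7=C8 alkene is left untouched.

**Step 7**
Reactants: 10 3,3-(ethylenedioxy)drim-7-en-11-ol
Product: 11 11-hydroxydrim-7-en-3-one
Conditions: 1 M HCl, THF, rt
Reagents that add atoms: water, O
Why: Aqueous acid hydrolysis of the dioxolane (acetal hydrolysis) frees the C3 ketone under conditions too mild to move the trisubstituted alkene or affect the primary alcohol.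

**Step 8**
Reactants: 11 11-hydroxydrim-7-en-3-one
Product: 12 drim-7-ene-3,11-diol with axial C3 hydroxyl
Conditions: LiBH(s-Bu)3 (excess), THF, −78 °C; then NaOH, H2O2, 0 °C
Reagents that add atoms: none
Why: Reduction with a bulky trialkylborohydride attacks a 4,4-dimethyl-3-ketone of a trans-decalin from the equatorial direction, so the hydroxyl should end up axial, on the face of H5 and opposite the C10 methyl, which sets C3.

**Step 9**
Reactants: 12 drim-7-ene-3,11-diol with axial C3 hydroxyl; 13 umbelliferone
Product: 14 7-[(3-hydroxydrim-7-en-11-yl)oxy]coumarin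
Conditions: PPh3, DIAD, THF, 0 °C → rt
Reagents that add atoms: none
Why: Mitsunobu etherification with the acidic phenol should take place only at the primary C11 alcohol, since the axial, neopentyl C3 alcohol cannot be displaced; no stereocentre is involved.

**Step 10**
Reactants: 14 7-[(3-hydroxydrim-7-en-11-yl)oxy]coumarin
Product: 15 C3 tert-butyldimethylsilyl ether of 14
Conditions: TBSOTf, 2,6-lutidine, CH2Cl2, 0 °C
Reagents that add atoms: tert-butyldimethylsilyl trifluoromethanesulfonate, CC(C)(C)[Si](C)(C)OS(=O)(=O)C(F)(F)F
Why: Silylation with the silyl triflate covers the hindered secondary alcohol before the chromium oxidation; a silyl group is chosen because it can later be removed without base.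

**Step 11**
Reactants: 15 C3 tert-butyldimethylsilyl ether of 14
Product: 16 6-oxo derivative of 15 (drim-7-en-6-one)
Conditions: CrO3, 3,5-dimethylpyrazole, CH2Cl2, −20 °C
Reagents that add atoms: chromium trioxide, O=[Cr](=O)=O
Why: Allylic C–H oxidation with the hexavalent chromium–dimethylpyrazole complex converts a ring methylene next to a trisubstituted alkene into the enone, and C6 should be preferred over the crowded tertiary C9–H and the C12 methyl; no stereocentre is touched.

**Step 12**
Reactants: 16 6-oxo derivative of 15
Product: 17 ferocaulidin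
Conditions: HF·pyridine, THF, 0 °C → rt
Reagents that add atoms: none
Why: Fluoride-mediated desilylation under mildly acidic conditions frees the C3 alcohol while avoiding base, which could deprotonate C9 and expel umbelliferone from C11 by vinylogous beta-elimination.

**Compound list**

1 | (S)-(+)-carvone, (5S)-2-methyl-5-(prop-1-en-2-yl)cyclohex-2-en-1-one | CC1=CC[C@@H](CC1=O)C(C)=C | starting material
2 | trans-6-methylcarvone, (5S,6R)-2,6-dimethyl-5-(prop-1-en-2-yl)cyclohex-2-en-1-one (major epimer drawn) | CC1=CC[C@H](C(C)=C)[C@@H](C)C1=O | intermediate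
3 | acrylonitrile | C=CC#N | starting material
4 | 6-(2-cyanoethyl)-6-methylcarvone; cyanoethyl trans and methyl cis to the isopropenyl group | CC1=CC[C@H](C(C)=C)[C@@](C)(CCC#N)C1=O | intermediate
5 | 3-imino-11-nordrim-7-en-9-one (N–H ketimine, trans-fused) | CC1=CC[C@@H]2C(C)(C)C(=N)CC[C@@]2(C)C1=O | intermediate
6 | 11-nordrim-7-ene-3,9-dione, trans-fused (H5 opposite the C10 methyl) | CC1=CC[C@@H]2C(C)(C)C(=O)CC[C@@]2(C)C1=O | intermediate
7 | 3,3-(ethylenedioxy)-11-nordrim-7-en-9-one | CC1=CC[C@@H]2C(C)(C)C3(OCCO3)CC[C@@]2(C)C1=O | intermediate
8 | 3,3-(ethylenedioxy)drima-7,9(11)-diene | CC1=CC[C@@H]2C(C)(C)C3(OCCO3)CC[C@@]2(C)C1=C | intermediate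
9 | B-[3,3-(ethylenedioxy)drim-7-en-11-yl]-9-borabicyclo[3.3.1]nonane | CC1=CC[C@@H]2C(C)(C)C3(OCCO3)CC[C@@]2(C)[C@@H]1CB1C2CCCC1CCC2 | intermediate
10 | 3,3-(ethylenedioxy)drim-7-en-11-ol (H9 cis to H5; C11 cis to the C10 methyl) | CC1=CC[C@@H]2C(C)(C)C3(OCCO3)CC[C@@]2(C)[C@@H]1CO | intermediate
11 | 11-hydroxydrim-7-en-3-one | CC1=CC[C@@H]2C(C)(C)C(=O)CC[C@@]2(C)[C@@H]1CO | intermediate
12 | drim-7-ene-3,11-diol, C3 hydroxyl axial (on the H5 face) | CC1=CC[C@@H]2C(C)(C)[C@@H](O)CC[C@@]2(C)[C@@H]1CO | intermediate
13 | umbelliferone (7-hydroxycoumarin) | O=c1ccc2ccc(O)cc2o1 | starting material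
14 | 7-[(3-hydroxydrim-7-en-11-yl)oxy]coumarin (6-deoxoferocaulidin) | CC1=CC[C@@H]2C(C)(C)[C@@H](O)CC[C@@]2(C)[C@@H]1COc1ccc2ccc(=O)oc2c1 | intermediate
15 | C3 tert-butyldimethylsilyl ether of 14 | CC1=CC[C@@H]2C(C)(C)[C@@H](O[Si](C)(C)C(C)(C)C)CC[C@@]2(C)[C@@H]1COc1ccc2ccc(=O)oc2c1 | intermediate
16 | C3 tert-butyldimethylsilyl ether of ferocaulidin (6-oxo derivative of 15) | CC1=CC(=O)[C@@H]2C(C)(C)[C@@H](O[Si](C)(C)C(C)(C)C)CC[C@@]2(C)[C@@H]1COc1ccc2ccc(=O)oc2c1 | intermediate
17 | ferocaulidin, (3S,5S,9R,10S)-7-[(3-hydroxy-6-oxodrim-7-en-11-yl)oxy]coumarin | CC1=CC(=O)[C@@H]2C(C)(C)[C@@H](O)CC[C@@]2(C)[C@@H]1COc1ccc2ccc(=O)oc2c1 | target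

**Step count and risks**

Total step count: 12. Longest linear sequence: 12 steps, from (S)-(+)-carvone 1 to 17.

Steps most likely to fail:

1. Step 3. The tertiary C4 radical may be reduced to the isopropyl group, or may add to the enone of a second molecule, before it closes onto the weakly accepting nitrile; the iminyl radical may also reopen. Fallback (sets out from 4, returns at 6): Markovnikov addition of HBr (HBr in AcOH, 0 °C) to the isopropenyl group should give the tertiary bromide F1. Slow syringe-pump addition of Bu3SnH with AIBN in refluxing benzene then generates the same C4 radical by bromine abstraction, at a hydride concentration low enough for the 6-exo closure onto the nitrile to outrun reduction. The resulting ketimine 5 is hydrolysed with 1 M HCl as before, and the route is rejoined at 6.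

2. Step 2. Acrylonitrile may polymerise anionically, the alpha-cyano carbanion formed first may add back into the enone (a double Michael reaction to a bicyclo[2.2.2]octanone), and facial selectivity may erode. Fallback (sets out from 2, returns at 4): the same lithium enolate is alkylated with allyl bromide, a reaction known to proceed anti to the isopropenyl group, to give 6-allyl-6-methylcarvone F2. An aldehyde-selective, nitrite-modified Wacker oxidation of the monosubstituted alkene (PdCl2(PhCN)2, CuCl2, AgNO2, O2, t-BuOH/MeNO2) should give the aldehyde F3, the 1,1-disubstituted and enone alkenes being inert. Condensation with NH2OH·HCl/NaOAc gives the aldoxime F4, and dehydration with Ac2O on warming gives nitrile 4.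

3. Step 11. Hydrogen abstraction may occur at the tertiary allylic C9–H (leading to the transposed 8-en-7-one) or at the C12 methyl in competition with C6. Fallback (sets out from 15, returns at 16): hydroxyselenation with PhSeCl in aqueous MeCN should add selenium to C7 from the face opposite the C10 methyl and water to the tertiary C8 in a trans-diaxial (Fürst–Plattner) sense, giving the hydroxy selenide F5. Oxidation with H2O2 gives the selenoxide F6, whose syn elimination can only run toward C6 because C8 bears no hydrogen, and this gives the tertiary allylic alcohol F7. Pyridinium chlorochromate, C5H5NH[CrO3Cl], in CH2Cl2 then effects the Babler–Dauben oxidative 1,3-transposition to the 7-en-6-one 16.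

**Further compounds**

F1 | step 3 | 6-(2-bromopropan-2-yl) analogue of 4 (tertiary bromide at C4) | CC1=CC[C@H](C(C)(C)Br)[C@@](C)(CCC#N)C1=O
F2 | step 2 | 6-allyl-6-methylcarvone (allyl trans to the isopropenyl group) | CC1=CC[C@H](C(C)=C)[C@@](C)(CC=C)C1=O
F3 | step 2 | 6-methyl-6-(3-oxopropyl)carvone | CC1=CC[C@H](C(C)=C)[C@@](C)(CCC=O)C1=O
F4 | step 2 | aldoxime of F3 (E/Z mixture) | CC1=CC[C@H](C(C)=C)[C@@](C)(CCC=NO)C1=O
F5 | step 11 | 8-hydroxy-7-(phenylselanyl) adduct of 15 (Se on C7 opposite the C10 methyl, OH on C8 on the C10-methyl face, both axial) | C[C@@]1(O)[C@@H]([Se]c3ccccc3)C[C@@H]2C(C)(C)[C@@H](O[Si](C)(C)C(C)(C)C)CC[C@@]2(C)[C@@H]1COc1ccc2ccc(=O)oc2c1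
F6 | step 11 | selenoxide of F5 (mixture at selenium) | C[C@@]1(O)[C@@H]([Se](=O)c3ccccc3)C[C@@H]2C(C)(C)[C@@H](O[Si](C)(C)C(C)(C)C)CC[C@@]2(C)[C@@H]1COc1ccc2ccc(=O)oc2c1
F7 | step 11 | 8-hydroxydrim-6-ene tertiary allylic alcohol (C3 silyl ether, C11 coumarinyl ether) | C[C@@]1(O)C=C[C@@H]2C(C)(C)[C@@H](O[Si](C)(C)C(C)(C)C)CC[C@@]2(C)[C@@H]1COc1ccc2ccc(=O)oc2c1
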